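The strategy treats pyranone ring C of the flavone as the furanone ring of a 2-arylbenzofuran-3-one widened by one atom. That atom is C3, the CH lodged between C2, which carries ring B, and carbonyl carbon C4. Cutting C2–C3 and C3–C4 leads back to a one-carbon carbene unit and the 3-silyloxybenzofuran 9. Compound 9 already holds ring A, ring B, O1 and all five methoxy groups. In one operation dibromocarbene cyclopropanates the electron-rich furan C2=C3 bond of 9, and the adduct opens to 3-bromoflavone 13, making both bonds and ring C. Three conventional steps deliver 9, and one reductive debromination finishes the synthesis.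

Key step: step 4

Assumption: in step 1 AlCl3 is taken to cleave the ortho methoxy group wedged between the acyl group and a second methoxy group (C2' of 3), in line with the behaviour of crowded ortho ethers in related polymethoxyaryl ketones. The constitution of 5 is to be checked by NOE/HMBC before material is carried on.

Step 1
Reactants: 1 1,2,3,5-tetramethoxybenzene; 2 chloroacetyl chloride
Product: 4 2-chloro-1-(2-hydroxy-3,4,6-trimethoxyphenyl)ethan-1-one, via tetramethoxyphenacyl chloride 3 (not isolated)
Conditions: AlCl3 (3 equiv), CH2Cl2, 0 °C to reflux; then ice/aq. HCl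
Reagents that add atoms: chloroacetyl chloride (reactant 2), ClCC(Cl)=O
Why: Friedel–Crafts acylation at one of the two equivalent free positions of the very electron-rich arene should give 3, after which AlCl3 chelated between the carbonyl oxygen and an ortho ether lets chloride attack that ether's methyl group, preferring the C2' methoxy because it is forced out of the ring plane between the acyl group and the C3' methoxy and is therefore the more Lewis-basic and more strained one.

Step 2
Reactants: 4 2-chloro-1-(2-hydroxy-3,4,6-trimethoxyphenyl)ethan-1-one
Product: 5 4,6,7-trimethoxybenzofuran-3(2H)-one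
Conditions: NaOAc (3 equiv), MeOH, reflux
Reagents that add atoms: none
Why: Intramolecular Williamson-type O-alkylation (5-exo-tet SN2 attack of the phenoxide on the neighbouring chloromethyl ketone) is the standard closure of coumaran-3-ones, and the weak base together with the donor-deactivated carbonyl group keeps aldol self-condensation of 5 low.

Step 3
Reactants: 5 4,6,7-trimethoxybenzofuran-3(2H)-one; 6 4-bromo-1,2-dimethoxybenzene
Product: 9 tert-butyl{[2-(3,4-dimethoxyphenyl)-4,6,7-trimethoxybenzofuran-3-yl]oxy}dimethylsilane, via 2-arylbenzofuranone 7 (not isolated), via arylated enolate 8 (not isolated)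
Conditions: Pd(OAc)2 (2 mol %), P(t-Bu)3 (4 mol %), NaOtBu (2.3 equiv), toluene/THF, 70 °C, argon; then TBSCl (2 equiv), 0 °C to rt
Reagents that add atoms: 4-bromo-1,2-dimethoxybenzene (reactant 6), COc1ccc(Br)cc1OC; tert-butyldimethylsilyl chloride (TBSCl), CC(C)(C)[Si](C)(C)Cl
Why: Buchwald–Hartwig–Miura α-arylation of a fully enolised ketone (oxidative addition of 6 to zerovalent palladium, enolate binding, reductive elimination) should place ring B on C2, the more acidic ketone 7 is deprotonated at once to the aromatic benzofuran-3-olate 8, which resists a second arylation for steric reasons, and the hard silicon electrophile then reacts at oxygen, so that the autoxidation-prone 7 (racemic at C2, a centre that is erased on enolisation) is never handled.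

Step 4
Reactants: 9 tert-butyl{[2-(3,4-dimethoxyphenyl)-4,6,7-trimethoxybenzofuran-3-yl]oxy}dimethylsilane; 10 bromoform
Product: 13 3-bromo-2-(3,4-dimethoxyphenyl)-5,7,8-trimethoxy-4H-chromen-4-one, via dibromocyclopropane adduct 11 (not isolated), via silyloxyflavylium bromide 12 (not isolated)
Conditions: CHBr3 (3 equiv), KOtBu (4 equiv, added in portions to 9 and 10), toluene, −20 °C to rt; aq. NH4Cl
Reagents that add atoms: bromoform (reactant 10), BrC(Br)Br
Why: Proposed new method: KOtBu turns 10 into dibromocarbene by α-elimination, the electrophilic carbene adds in a concerted [2+1] fashion to the C2=C3 bond of the furan ring of 9 to give the cis-fused adduct 11, the endo bromide of 11 ionises while the former C2–C3 bond breaks in a disrotatory 2π-electrocyclic opening to the aromatic 4-silyloxyflavylium ion 12, and transfer of the silyl group from the C4 oxygen to tert-butoxide unveils the carbonyl group of 13. The closest known reaction types are the dihalocarbene homologation of cyclic silyl enol ethers to ring-enlarged 2-haloenones and the Ciamician–Dennstedt carbon insertion into pyrroles and indoles; a 3-silyloxybenzofuran has not served as substrate, which is why the step carries the label. Ring C is closed by ring expansion and not by joining two chain ends: the five-membered furan ring takes up the carbene carbon as C3, so that C2–C3 and C3–C4 are formed and the old bond between C2 and the silyloxy carbon is given up. No stereocentre is created in 13; the two in 11 are transient and cis by ring strain, and the geminal dibromide offers an endo leaving group whichever face the carbene attacks. The step needs site selectivity for the enol-ether bond over the methoxylated rings A and B, which is secured by two oxygen donors (O1 on C2, the silyloxy group on C3) sitting on a bond whose sacrifice costs only the small furan resonance energy, while the bulky TBS group should withstand KOtBu long enough to prevent C-alkylation of a free enolate. Constitutional selectivity is built in, because a carbon wedged between the carbon bearing ring B and the oxygenated carbon can only give the 2-aryl (flavone) and never the 3-aryl (isoflavone) skeleton, and formation of the flavylium ion supplies the driving force.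

Step 5
Reactants: 13 3-bromo-2-(3,4-dimethoxyphenyl)-5,7,8-trimethoxy-4H-chromen-4-one
Product: 14 isosinensetin, 2-(3,4-dimethoxyphenyl)-5,7,8-trimethoxy-4H-chromen-4-one
Conditions: Pd(PPh3)4 (5 mol %), HCO2Na (3 equiv), DMF, 90 °C
Reagents that add atoms: none
Why: Palladium-catalysed formate hydrodehalogenation (oxidative addition of the activated C3–Br bond of the α-bromoenone to zerovalent palladium, exchange of bromide for formate, loss of CO2 to a palladium hydride, reductive elimination) should install C3–H without touching the C2=C3 bond, the carbonyl group or the aryl methyl ethers.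

Compound list
1 | 1,2,3,5-tetramethoxybenzene | COc1cc(OC)c(OC)c(OC)c1 | starting material
2 | chloroacetyl chloride | ClCC(Cl)=O | starting material
3 | 2-chloro-1-(2,3,4,6-tetramethoxyphenyl)ethan-1-one (tetramethoxyphenacyl chloride, not isolated) | COc1cc(OC)c(C(=O)CCl)c(OC)c1OC | intermediate
4 | 2-chloro-1-(2-hydroxy-3,4,6-trimethoxyphenyl)ethan-1-one | COc1cc(OC)c(C(=O)CCl)c(O)c1OC | intermediate
5 | 4,6,7-trimethoxybenzofuran-3(2H)-one | COc1cc(OC)c2c(c1OC)OCC2=O | intermediate
6 | 4-bromo-1,2-dimethoxybenzene | COc1ccc(Br)cc1OC | starting material
7 | 2-(3,4-dimethoxyphenyl)-4,6,7-trimethoxybenzofuran-3(2H)-one (racemic at C2, not isolated) | COc1ccc(C2Oc3c(OC)c(OC)cc(OC)c3C2=O)cc1OC | intermediate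
8 | sodium 2-(3,4-dimethoxyphenyl)-4,6,7-trimethoxybenzofuran-3-olate (not isolated) | [Na+].[O-]c1c(-c2ccc(OC)c(OC)c2)oc2c(OC)c(OC)cc(OC)c12 | intermediate
9 | tert-butyl{[2-(3,4-dimethoxyphenyl)-4,6,7-trimethoxybenzofuran-3-yl]oxy}dimethylsilane | COc1ccc(-c2oc3c(OC)c(OC)cc(OC)c3c2O[Si](C)(C)C(C)(C)C)cc1OC | intermediate
10 | bromoform | BrC(Br)Br | starting material
11 | 1,1-dibromo-6b-[(tert-butyldimethylsilyl)oxy]-1a-(3,4-dimethoxyphenyl)-3,4,6-trimethoxy-1a,6b-dihydro-1H-cyclopropa[b]benzofuran (racemic, cis ring fusion enforced, not isolated) | COc1ccc(C23Oc4c(OC)c(OC)cc(OC)c4C2(O[Si](C)(C)C(C)(C)C)C3(Br)Br)cc1OC | intermediate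
12 | 3-bromo-4-[(tert-butyldimethylsilyl)oxy]-2-(3,4-dimethoxyphenyl)-5,7,8-trimethoxychromenylium bromide (not isolated) | COc1ccc(-c2[o+]c3c(OC)c(OC)cc(OC)c3c(O[Si](C)(C)C(C)(C)C)c2Br)cc1OC.[Br-] | intermediate
13 | 3-bromo-2-(3,4-dimethoxyphenyl)-5,7,8-trimethoxy-4H-chromen-4-one | COc1ccc(-c2oc3c(OC)c(OC)cc(OC)c3c(=O)c2Br)cc1OC | intermediate
14 | isosinensetin, 2-(3,4-dimethoxyphenyl)-5,7,8-trimethoxy-4H-chromen-4-one (no stereocentre) | COc1ccc(-c2cc(=O)c3c(OC)cc(OC)c(OC)c3o2)cc1OC | target

Total step count: 5. Longest linear sequence: 5 steps (1 → 4 → 5 → 9 → 13 → 14).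

Steps most likely to fail

1. Step 4 (the labelled step). Three things may go wrong.
- The carbene may be consumed by tert-butoxide and tert-butanol faster than it adds to the crowded, tetrasubstituted and partly aromatic C2=C3 bond.
- The silyl ether may be cleaved early, which would divert the reaction to alkylation of the enolate at C2.
- Residual base may attack the new pyranone ring at C2, which is why the base is dosed into the mixture of 9 and 10.

The fallback uses known chemistry only, sets out from 4 and comes back to the route at 14. Reductive dechlorination of 4 with Zn dust in AcOH should give 1-(2-hydroxy-3,4,6-trimethoxyphenyl)ethan-1-one F1. Claisen–Schmidt condensation of F1 with 3,4-dimethoxybenzaldehyde (KOH, EtOH, rt) should give (E)-3-(3,4-dimethoxyphenyl)-1-(2-hydroxy-3,4,6-trimethoxyphenyl)prop-2-en-1-one F2. Oxidative cyclisation of F2 with catalytic I2 in DMSO at about 130 °C should give 14 directly. Ring C is then closed end to end through the O1–C2 bond.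

2. Step 3. Four things may go wrong.
- Aldol-type self-condensation of 5 may outrun the coupling.
- Reductive elimination from a stabilised, chelating enolate may be slow, or a second arylation at C2 may set in.
- Traces of air may oxidise C2.
- O-silylation in the pocket between the C4 methoxy group and ring B may stay incomplete.

The fallback sets out from 5 and comes back at 9. It masks the ketone first and makes the C2–aryl bond by C–H functionalisation of the aromatic heterocycle instead of enolate coupling. Soft enolisation of 5 (TBSOTf, Et3N, CH2Cl2, 0 °C) should give tert-butyl[(4,6,7-trimethoxybenzofuran-3-yl)oxy]dimethylsilane F3. Direct arylation of the furan C2–H bond of F3 with 6 by concerted metalation–deprotonation should then give 9 (Pd(OAc)2, PCy3·HBF4, PivOH, K2CO3, anhydrous DMA, 100 °C). The only other ring C–H, at C5, is shielded by two flanking methoxy groups.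

3. Step 1. Ether cleavage may occur at the C6' methoxy group instead of C2', which would lead into the 5,6,7-oxygenated series, or it may go on to a second ether.

The fallback sets out from 2 and comes back at 4. It replaces 1 by a phenol whose free oxygen is fixed before the acylation, so no site-selective ether cleavage is needed. Acid-catalysed Dakin oxidation (H2O2, cat. H2SO4, MeOH) of purchased 2,3,5-trimethoxybenzaldehyde F4 should give 2,3,5-trimethoxyphenol F5. O-acylation of F5 with 2 (Et3N, CH2Cl2, 0 °C) should give 2,3,5-trimethoxyphenyl chloroacetate F6. Fries rearrangement of F6 (BF3·OEt2, 75 °C) should move the acyl group to the chelation-favoured ortho position C6 and give 4. A para-migrated by-product cannot close to a benzofuranone, so no constitutional isomer of 5 can arise.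

Further compounds
F1 | step 4 | 1-(2-hydroxy-3,4,6-trimethoxyphenyl)ethan-1-one | CC(=O)c1c(O)c(OC)c(OC)cc1OC
F2 | step 4 | (E)-3-(3,4-dimethoxyphenyl)-1-(2-hydroxy-3,4,6-trimethoxyphenyl)prop-2-en-1-one | COc1ccc(/C=C/C(=O)c2c(O)c(OC)c(OC)cc2OC)cc1OC
F3 | step 3 | tert-butyl[(4,6,7-trimethoxybenzofuran-3-yl)oxy]dimethylsilane | COc1cc(OC)c2c(O[Si](C)(C)C(C)(C)C)coc2c1OC
F4 | step 1 | 2,3,5-trimethoxybenzaldehyde (purchased) | COc1cc(C=O)c(OC)c(OC)c1
F5 | step 1 | 2,3,5-trimethoxyphenol | COc1cc(O)c(OC)c(OC)c1
F6 | step 1 | 2,3,5-trimethoxyphenyl chloroacetate | COc1cc(OC(=O)CCl)c(OC)c(OC)c1
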